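**Plan**
1. Numbering: ring A is C1–C6 (C1 bears the acyl group, C4 the OH, C3 and C5 the OMe groups). The side chain is C7 (C=O), C8 (stereocentre, O-aryl) and C9 (CH2OH). Ring B is the syringic acid unit on the C8 oxygen.
2. Enabling feature: ring A is a symmetric 4-acyl-2,6-dimethoxyphenol. C3–C4–C5 with its three oxygens is 1,3-dimethoxyacetone. C2–C1–C6 is the three-carbon backbone of a 2-acylmalonaldehyde whose acyl group already is C7–C9 with ring B attached.
3. Retrosynthetic cuts, in order: silyl ether and tert-butyl ester; C2–C3 and C5–C6 of ring A; C1–C7 (C-acylation of 3-(dimethylamino)acrolein); C8–O(ring B).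
4. Forward order: ring B is bought as syringic acid. The C8–O ether is made first, then C7–C1. Ring A, the only ring that is built, closes in the penultimate step, and one acidolysis finishes the synthesis.
5. Stereochemistry: C8 comes from the chiral pool (methyl (S)-glycerate acetonide). One Mitsunobu inversion turns S into R, and the centre is then carried under conditions chosen against enolisation.

Key step: step 7

Assumption: the push–pull C=C bond of 10 is drawn E but rotates easily, so its geometry has no bearing on the ring closure; compounds 1, 4, 8 and 11 are taken as catalogue chemicals.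

**Step 1**
Reactants: 1 methyl (S)-2,2-dimethyl-1,3-dioxolane-4-carboxylate
Product: 2 methyl (S)-2,3-dihydroxypropanoate
Conditions: Dowex 50WX8 (H+ form), MeOH–H2O 9:1, 40 °C; filter, concentrate
Reagents that add atoms: none
Why: Acid-catalysed acetal hydrolysis frees the diol without breaking any bond at the stereocentre, so the S configuration is retained and the methyl ester survives in methanol.

**Step 2**
Reactants: 2 methyl (S)-2,3-dihydroxypropanoate
Product: 3 methyl (S)-3-[(tert-butyldimethylsilyl)oxy]-2-hydroxypropanoate
Conditions: TBSCl (1.05 equiv), imidazole (2 equiv), CH2Cl2, 0 °C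
Reagents that add atoms: tert-butyldimethylsilyl chloride, CC(C)(C)[Si](C)(C)Cl
Why: Chemoselective silyl ether formation takes the unhindered primary hydroxyl in preference to the secondary, ester-deactivated one, a standard discrimination in the glycerate series.

**Step 3**
Reactants: 4 syringic acid
Product: 5 tert-butyl 4-hydroxy-3,5-dimethoxybenzoate
Conditions: Me2NCH(Ot-Bu)2 (4 equiv), toluene, 80 °C
Reagents that add atoms: N,N-dimethylformamide di-tert-butyl acetal, CN(C)C(OC(C)(C)C)OC(C)(C)C
Why: Esterification with a formamide acetal alkylates only the carboxylic acid, while the much less acidic, doubly flanked phenol stays free, as is known for hydroxybenzoic acids.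

**Step 4**
Reactants: 3 methyl (S)-3-[(tert-butyldimethylsilyl)oxy]-2-hydroxypropanoate; 5 tert-butyl 4-hydroxy-3,5-dimethoxybenzoate
Product: 6 tert-butyl 4-{[(2R)-3-[(tert-butyldimethylsilyl)oxy]-1-methoxy-1-oxopropan-2-yl]oxy}-3,5-dimethoxybenzoate
Conditions: PPh3, DIAD, THF, 0 °C → rt
Reagents that add atoms: none
Why: In this Mitsunobu etherification the acidic para-ester phenol displaces the oxyphosphonium group of the α-hydroxy ester by SN2 with inversion, which sets C8 as R; lactate-type esters and 2,6-dimethoxyphenols are proven partners.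

**Step 5**
Reactants: 6 tert-butyl 4-{[(2R)-3-[(tert-butyldimethylsilyl)oxy]-1-methoxy-1-oxopropan-2-yl]oxy}-3,5-dimethoxybenzoate
Product: 7 (2R)-2-[4-(tert-butoxycarbonyl)-2,6-dimethoxyphenoxy]-3-[(tert-butyldimethylsilyl)oxy]propanoic acid
Conditions: LiOH·H2O (1.5 equiv), THF–H2O 3:1, 0 °C; cold 0.5 M HCl to pH 3–4
Reagents that add atoms: lithium hydroxide, [Li+].[OH-]
Why: Saponification of the unhindered, inductively activated methyl ester at 0 °C is much faster than attack on the aryl tert-butyl ester and than α-deprotonation, as in the 2-aryloxypropanoate series, so C8 stays R.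

**Step 6**
Reactants: 7 (2R)-2-[4-(tert-butoxycarbonyl)-2,6-dimethoxyphenoxy]-3-[(tert-butyldimethylsilyl)oxy]propanoic acid; 8 (E)-3-(dimethylamino)acrolein
Product: 10 tert-butyl 4-{[(2R,4E)-1-[(tert-butyldimethylsilyl)oxy]-5-(dimethylamino)-4-formyl-3-oxopent-4-en-2-yl]oxy}-3,5-dimethoxybenzoate, via acid chloride 9 (not isolated)
Conditions: 1-chloro-N,N,2-trimethylprop-1-en-1-amine (1.1 equiv), CH2Cl2, 0 °C; then 8 (1.5 equiv), 2,6-lutidine (1.2 equiv), −20 °C → rt
Reagents that add atoms: 1-chloro-N,N,2-trimethylprop-1-en-1-amine (Ghosez reagent), CC(C)=C(Cl)N(C)C (chlorine of 9 only)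
Why: Neutral acid chloride formation with an α-chloroenamine is followed by C-acylation of a push–pull enamine at its nucleophilic α-carbon, the reaction type established for 3-(dimethylamino)acrylates and β-enaminones; O-acylation is reversible whereas loss of the C2 proton makes C-acylation final, and the weak hindered base in place of a trialkylamine avoids ketene formation, so C8 stays R.

**Step 7**
Reactants: 10 tert-butyl 4-{[(2R,4E)-1-[(tert-butyldimethylsilyl)oxy]-5-(dimethylamino)-4-formyl-3-oxopent-4-en-2-yl]oxy}-3,5-dimethoxybenzoate; 11 1,3-dimethoxyacetone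
Product: 15 tert-butyl 4-{[(2R)-3-[(tert-butyldimethylsilyl)oxy]-1-(4-hydroxy-3,5-dimethoxyphenyl)-1-oxopropan-2-yl]oxy}-3,5-dimethoxybenzoate, via lithium enolate 12 (not isolated), via open-chain enedione 13 (not isolated), via cyclohexadienone 14 (not isolated)
Conditions: 11 (1.2 equiv), LiN(SiMe3)2 (1.05 equiv), THF, −78 °C; 10, −78 → −20 °C; t-BuOH (5 equiv), −20 → 40 °C; AcOH quench
Reagents that add atoms: LiN(SiMe3)2, [Li+].C[Si](C)(C)[N-][Si](C)(C)C (lithium of 12 only)
Why: Proposed new method: the preformed lithium enolate 12 attacks an aldehyde-level carbon of 10 under kinetic control (conjugate addition at the aminomethine carbon; a competing aldol addition at the formyl carbon is reversible and, by the symmetry of 11, leads to the same ring), and once tert-butanol allows proton shuttling dimethylamine is expelled to give 13, held as its delocalised enolate (C2–C3 bond). The remaining methoxy-bearing methylene carbon C5 then closes ring A onto the formyl carbon C6 in a favoured 6-(enolendo)-exo-trig aldol step (C5–C6 bond), water is lost, and dienone 14 tautomerises to the phenol, whose lithium phenoxide absorbs the single equivalent of base, so the medium becomes only weakly basic as the cascade proceeds. The closest known reaction type is the base-mediated 3+3 phenol synthesis from ketones with two α-methylene groups and 2-acceptor-substituted malonaldehyde equivalents (sodium nitromalonaldehyde, 3-amino-2-nitroacroleins, vinamidinium salts, and 3-formylchromones as cyclic 2-acyl-3-aryloxyacroleins); the untested elements are the acyclic 2-acyl enaminal, the unactivated dialkoxyacetone and the enolisable centre next to the acyl group. No stereocentre is created, and C8 only has to survive, which rests on the vinylogous-amide character of its ketone in 10, on the anionic (enolate or phenoxide) nature of every species after the first bond, and on the hindered C8 methine being kinetically less acidic than the C5 methylene. Reaction at the formyl and aminomethine carbons instead of the C7 ketone follows from their lower steric demand and higher electrophilicity, and regiochemistry is not an issue because both α-carbons of 11 are equivalent. Secondary-ammonium carboxylate buffers are avoided on purpose, since an enamine at C4 would aromatise to a 4-(dialkylamino)arene, whereas without acid the liberated dimethylamine does not condense with the enolate-deactivated C4 carbonyl and C4 keeps its oxygen.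

**Step 8**
Reactants: 15 tert-butyl 4-{[(2R)-3-[(tert-butyldimethylsilyl)oxy]-1-(4-hydroxy-3,5-dimethoxyphenyl)-1-oxopropan-2-yl]oxy}-3,5-dimethoxybenzoate
Product: 16 4-{[(2R)-3-hydroxy-1-(4-hydroxy-3,5-dimethoxyphenyl)-1-oxopropan-2-yl]oxy}-3,5-dimethoxybenzoic acid (CNP0511559.1)
Conditions: TFA–CH2Cl2–H2O 10:10:1, 0 °C → rt; co-evaporation with toluene, then MeOH
Reagents that add atoms: none
Why: Acidolysis cleaves the tert-butyl ester by alkyl–oxygen fission and hydrolyses the primary silyl ether in the same pot, and the non-basic medium avoids retro-aldol, E1cB dehydration and base-induced epimerisation of the β-hydroxy-α-aryloxy ketone.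

**Compound list**
1 | methyl (S)-2,2-dimethyl-1,3-dioxolane-4-carboxylate | COC(=O)[C@@H]1COC(C)(C)O1 | starting material
2 | methyl (S)-2,3-dihydroxypropanoate | COC(=O)[C@@H](O)CO | intermediate
3 | methyl (S)-3-[(tert-butyldimethylsilyl)oxy]-2-hydroxypropanoate | COC(=O)[C@@H](O)CO[Si](C)(C)C(C)(C)C | intermediate
4 | syringic acid | COc1cc(C(=O)O)cc(OC)c1O | starting material
5 | tert-butyl 4-hydroxy-3,5-dimethoxybenzoate | COc1cc(C(=O)OC(C)(C)C)cc(OC)c1O | intermediate
6 | (R)-aryloxy methyl ester (Mitsunobu product) | COC(=O)[C@@H](CO[Si](C)(C)C(C)(C)C)Oc1c(OC)cc(C(=O)OC(C)(C)C)cc1OC | intermediate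
7 | (R)-2-aryloxy-3-silyloxypropanoic acid | OC(=O)[C@@H](CO[Si](C)(C)C(C)(C)C)Oc1c(OC)cc(C(=O)OC(C)(C)C)cc1OC | intermediate
8 | (E)-3-(dimethylamino)acrolein | CN(C)/C=C/C=O | starting material
9 | (R)-acid chloride of 7 (not isolated) | ClC(=O)[C@@H](CO[Si](C)(C)C(C)(C)C)Oc1c(OC)cc(C(=O)OC(C)(C)C)cc1OC | intermediate
10 | (R)-2-acyl-3-(dimethylamino)acrolein carrying ring B and the silyloxymethyl group | CN(C)/C=C(\C=O)C(=O)[C@@H](CO[Si](C)(C)C(C)(C)C)Oc1c(OC)cc(C(=O)OC(C)(C)C)cc1OC | intermediate
11 | 1,3-dimethoxyacetone | COCC(=O)COC | starting material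
12 | lithium enolate of 11 (not isolated) | [Li+].[O-]C(=COC)COC | intermediate
13 | open-chain enedione after loss of dimethylamine, drawn as the neutral keto form, transient C3 centre and C=C geometry undefined (not isolated) | COCC(=O)C(OC)C=C(C=O)C(=O)[C@@H](CO[Si](C)(C)C(C)(C)C)Oc1c(OC)cc(C(=O)OC(C)(C)C)cc1OC | intermediate
14 | 4-acyl-2,6-dimethoxycyclohexa-2,4-dienone, keto tautomer of 15, transient C3 centre undefined (not isolated) | COC1C=C(C(=O)[C@@H](CO[Si](C)(C)C(C)(C)C)Oc2c(OC)cc(C(=O)OC(C)(C)C)cc2OC)C=C(OC)C1=O | intermediate
15 | (R)-target as TBS ether and tert-butyl ester, ring A phenol free | COc1cc(C(=O)[C@@H](CO[Si](C)(C)C(C)(C)C)Oc2c(OC)cc(C(=O)OC(C)(C)C)cc2OC)cc(OC)c1O | intermediate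
16 | CNP0511559.1, (R) | COc1cc(C(=O)[C@@H](CO)Oc2c(OC)cc(C(=O)O)cc2OC)cc(OC)c1O | target

**Step count**
Total steps: 8.
Longest linear sequence: 7 steps (1, 2, 4, 5, 6, 7, 8, counted from compound 1).

**Steps most likely to fail**

**1. Step 7.**
- The cascade may stall after the first carbon–carbon bond, because the open-chain intermediate rests as a delocalised enolate whose formyl group is a weak electrophile.
- Liberated dimethylamine may condense at the C4 carbonyl and divert the aromatisation towards nitrogen at C4.
- A slow closure leaves time for enolisation at C8, with erosion of enantiopurity and β-elimination of silanolate.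
- Fallback (known chemistry, ring A bought instead of built) sets out from 7 and returns at 16. Acid 7 is condensed with N,O-dimethylhydroxylamine hydrochloride (EDC·HCl, HOBt, N-methylmorpholine, CH2Cl2, 0 °C) to the (R)-Weinreb amide F1. Commercial 4-bromo-2,6-dimethoxyphenol is protected with MOMCl and i-Pr2NEt as 5-bromo-1,3-dimethoxy-2-(methoxymethoxy)benzene F2. n-BuLi (THF, −78 °C) converts it into 3,5-dimethoxy-4-(methoxymethoxy)phenyllithium F3. Addition of this aryllithium to the amide at −78 °C forms the C1–C7 bond through the chelated tetrahedral adduct and gives, after NH4Cl quench, the methoxymethyl-protected aryl ketone F4. The aqueous TFA conditions of step 8 then remove the methoxymethyl, silyl and tert-butyl groups together and deliver 16.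

**2. Step 6.**
- The vinylogous formamide may be acylated at oxygen and then condense with itself instead of being acylated at C2.
- Any ketene formation or enolisation of the activated acyl species would racemise C8.
- Fallback sets out from 7 and returns at 10. Acid 7 is converted (PhSH, EDC·HCl, HOBt, CH2Cl2, 0 °C) into the (R)-S-phenyl thioester F5. This is coupled under base-free Liebeskind–Srogl conditions with isoxazol-4-ylboronic acid (Pd2(dba)3, P(OEt)3, copper thiophene-2-carboxylate, THF, 45 °C) to the (R)-4-acylisoxazole F6. Reductive N–O cleavage (Mo(CO)6, MeCN–H2O, 80 °C) unmasks the (R)-2-acyl-3-aminoacrolein F7. Amine exchange with excess dimethylamine in THF under a nitrogen sweep gives 10.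

**3. Step 4.**
- The doubly ortho-substituted phenol may couple sluggishly, so that the hydrazide is alkylated instead.
- Silyl migration and incomplete inversion become competitive.
- Fallback sets out from 3 and returns at 6. Alcohol 3 is activated with Tf2O and 2,6-lutidine (CH2Cl2, −78 °C) as methyl (S)-3-[(tert-butyldimethylsilyl)oxy]-2-(trifluoromethylsulfonyloxy)propanoate F8. The cesium phenoxide of 5 (Cs2CO3, MeCN, 0 °C) displaces the triflate in a separate SN2 step with inversion to give 6.

**Further compounds**
F1 | step 7 | (R)-Weinreb amide of 7 | CON(C)C(=O)[C@@H](CO[Si](C)(C)C(C)(C)C)Oc1c(OC)cc(C(=O)OC(C)(C)C)cc1OC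
F2 | step 7 | 5-bromo-1,3-dimethoxy-2-(methoxymethoxy)benzene | COCOc1c(OC)cc(Br)cc1OC
F3 | step 7 | 3,5-dimethoxy-4-(methoxymethoxy)phenyllithium | [Li]c1cc(OC)c(OCOC)c(OC)c1
F4 | step 7 | (R)-methoxymethyl-protected aryl ketone | COCOc1c(OC)cc(C(=O)[C@@H](CO[Si](C)(C)C(C)(C)C)Oc2c(OC)cc(C(=O)OC(C)(C)C)cc2OC)cc1OC
F5 | step 6 | (R)-S-phenyl thioester of 7 | O=C(Sc1ccccc1)[C@@H](CO[Si](C)(C)C(C)(C)C)Oc1c(OC)cc(C(=O)OC(C)(C)C)cc1OC
F6 | step 6 | (R)-4-acylisoxazole | O=C(c1cnoc1)[C@@H](CO[Si](C)(C)C(C)(C)C)Oc1c(OC)cc(C(=O)OC(C)(C)C)cc1OC
F7 | step 6 | (R)-2-acyl-3-aminoacrolein (C=C geometry mobile) | NC=C(C=O)C(=O)[C@@H](CO[Si](C)(C)C(C)(C)C)Oc1c(OC)cc(C(=O)OC(C)(C)C)cc1OC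
F8 | step 4 | methyl (S)-3-[(tert-butyldimethylsilyl)oxy]-2-(trifluoromethylsulfonyloxy)propanoate | COC(=O)[C@@H](OS(=O)(=O)C(F)(F)F)CO[Si](C)(C)C(C)(C)C
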